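## The problem

Ferulsinaic acid (27) is a monocyclic cyclopentane with four of its five ring carbons substituted. C1 is quaternary (methyl and the 2‑carboxyethyl arm), C2 carries the CH2–O–coumarin unit, C3 a methyl group, C4 is the only methylene, and C5 carries the 2‑methylprop‑1‑enyl group. The target has no ring fusion to lean on, so the four stereocentres (1R,2R,3S,5S) must be related on a flexible five‑membered ring. The acid arm at C1, the alkenyl group at C5 and the methyl at C3 lie on one face; the aryloxymethyl group at C2 and the C1 methyl lie on the other. C1 cannot be corrected once made, so C1 and its neighbour C5 have to be fixed first and in the absolute sense. Held in a cis‑fused bicycle, they can then steer C3 (reagent approach from the open face) and C2 (equilibration next to a carbonyl group). The coumarin is a lactone and a Michael acceptor and will not tolerate ylides, hydrides or dissolving metals. The trisubstituted alkene will not tolerate ozone, hydrogenation or strong acid, and the acid must be masked while the aryl ether is made. The feature that opens the structure is the pair of cis one‑carbon branches on C1 and C5, the first carbon of the acid arm and the first alkenyl carbon. They are the carbonyl and acetal carbons of a cis‑fused α‑methyl γ‑lactone. C2 with its exocyclic carbon, C3 with its methyl and C4 are the five carbons of isoprene once the cyclopentane is read as a cyclohexene contracted by one carbon.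

## Retrosynthesis

**Aryl ether and acid (27 ⇒ 25 ⇒ 23 + 24).** The O–CH2 bond between the coumarin oxygen and the C2 methylene is cut, and the acid is carried as its methyl ester. Umbelliferone (24) is commercial and brings the whole heterocycle in one operation. Placing the coupling second to last keeps the coumarin away from every ylide, hydride and metal of the route. The forward reaction is a Mitsunobu etherification of the β‑branched primary alcohol 23. Saponification of 25 then has to leave the coumarin intact, which it does through reversible ring opening (26) and reclosure on acidification.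

**Acid arm (23 ⇒ 22 ⇒ 21 ⇒ 20 ⇒ 19 ⇒ 18).** The bond between the first and second carbon of the arm is cut. Displacement at the neopentyl carbon next to C1 is not realistic, whereas carbonyl olefination of the α‑quaternary aldehyde 20 with a phosphonoacetate anion is. The conjugated alkene of 21 is then reduced selectively beside the isolated trisubstituted one. Aldehyde 20 traces back through alcohol 19 to carboxylic acid 18, so the first carbon of the arm is the carbon already attached to C1.

**Alkenyl group (18 ⇒ 17 ⇒ 16).** The C=C bond is cut by a Wittig disconnection. The resulting cis formyl acid 17 exists as lactol 16. The two one‑carbon branches on C1 and C5 are therefore told apart by oxidation level, acid against aldehyde, with no protecting group. The forward step requires an isopropylidene ylide to trap the open form faster than C5 epimerises.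

**Acetal and hydroxymethyl group (16 ⇒ 15 ⇒ 14 ⇒ 13).** Lactol 16 comes from the menthyl acetal 15 by aqueous acid, which returns the auxiliary 4. The C2 hydroxymethyl group is held as a tert‑butyldiphenylsilyl ether because that group survives aqueous acid, ylide and hydride and is removed by fluoride beside an ester. Alcohol 14 is the reduction product of aldehyde 13.

**C2 and C3 (13 ⇒ 12 ⇒ 11).** The two C–H bonds at C2 and C3 are cut, leading to the tetrasubstituted enal 11. Hydrogen must come from the convex face of the cis‑fused bicycle to place the C3 methyl on the lactone face. This leaves the formyl group on that face as well (12). Base equilibration then moves it to the convex face, trans to the C3 methyl (13).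

**Ring contraction (11 ⇒ 10 ⇒ 9 ⇒ 8 ⇒ 7).** The C2–C3 bond is cut by an aldol condensation, leading to keto aldehyde 9, which is the ozonolysis product of cyclohexene 7. The formyl carbon of 11 is the extruded ring carbon, so C2 receives its exocyclic carbon without any addition to a hindered ketone. The forward reaction needs the aldehyde, not the methyl ketone, to act as the nucleophile, which amine catalysis provides.

**Cycloaddition (7 ⇒ 5 + 6).** The C1–C2 and C4–C5 bonds (C7a–C7 and C3a–C4 of 7) are cut, giving isoprene (6) and the α‑methyl butenolide 5. Against other [4+2] cuts of the six‑membered ring, this one sets the quaternary centre and its neighbour in a single step and leaves both one‑carbon branches at useful oxidation levels. It asks for addition anti to the menthyloxy group and for the methyl of 6 to end para to the carbonyl‑bearing carbon.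

**Dienophile (5 ⇒ 3 + 4; 3 ⇒ 2 ⇒ 1).** The acetal C–O bond is cut to give hydroxybutenolide 3 and (−)‑menthol (4). Compound 3 comes from 3‑methylfuran‑2‑carboxylic acid (1) by photooxygenation through endoperoxide 2. The carboxyl‑bearing carbon becomes the lactone carbonyl, which places the methyl group α to it.

## Roads not taken

**Alternative 1:** The ring is cut at C2–C3 and C3–C4, so that C3 with its methyl is a one‑carbon insert into cyclobutanone A2 (acid arm cis to the alkenyl group), itself the [2+2] adduct of a disubstituted ketene and a diene. In the forward sense diazoethane A3 adds to the strained ketone and the methylene carbon migrates with loss of nitrogen to give cyclopentanone A1.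
- Merits: it is the shortest assembly of the ring. The quaternary centre, the complete acid arm and the alkenyl group arrive in two C–C bond‑forming steps, and in step economy up to A1 it is clearly better than the chosen plan.
- Weak points for this target:
  - The ketene cycloaddition is racemic unless a separate solution for absolute control is found.
  - Migration of the methylene rather than the quaternary carbon, and a stop after one insertion, are not assured.
  - The C3 methyl is set only by equilibration next to the ketone.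
  - The C2 ketone of A1, flanked by a quaternary and a tertiary carbon, must still be homologated by one carbon and reduced to the 2,3‑trans CH–CH2O arrangement.
  - Diazoethane is hazardous on scale.
- Comparison: the chosen plan is longer, but it has a defined control element for every stereocentre and delivers the C2 carbon by ring contraction at the aldehyde level.

**Alternative 2:** The bond from C5 to the future alkenyl carbon is made in the key step. Triketone A5 is desymmetrised by an enamine aldol condensation catalysed by D‑proline A6 (Hajos–Parrish reaction), giving enedione A4. Its five‑membered ring is the target ring, its quaternary carbon is C1, and the cyclohexenone is a tether, later cut to release the three‑carbon acid arm and a formyl precursor of the alkenyl group.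
- Merits: the quaternary centre is set catalytically, in either enantiomeric series, on large scale, from cheap achiral material and without a stoichiometric auxiliary. In this respect it is better than the chosen plan, whose absolute control needs a diastereomer crystallisation and a sluggish cycloaddition.
- Weak points for this target:
  - The tether must be cut regioselectively on one side of its ketone.
  - The ring ketone next to C1 has to be α‑methylated and then homologated by one carbon at a neopentyl position, with substrate control over C2, C3 and C5.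
  - The two ketones must be kept apart throughout, which makes the sequence long.
- Comparison: the chosen plan has every substituent carbon in place at a workable oxidation level directly after the contraction, and a rigid bicycle on which C2 and C3 are set.

**Alternative 3:** The cut lies in the heterocycle. C4–C4a of the coumarin is disconnected to aryl propiolate A8, and a cationic monovalent gold catalyst closes the pyranone by 6‑endo hydroarylation para to the alkoxy group, giving ester A7 (identical with 25).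
- Merits: a plain aryl ether can be installed early and carried through ylide and hydride steps that a coumarin would not survive. That would remove the silyl protection and deprotection of the chosen plan, a real saving of two steps.
- Weak points for this target:
  - The saving is spent again on phenol differentiation, propiolate esterification and the cyclisation.
  - Closure ortho to the alkoxy group would give the 5‑alkoxy isomer.
  - The π‑acid can engage the electron‑rich trisubstituted alkene.
  - The cut says nothing about the cyclopentane, where the difficulty lies.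
- Comparison: the chosen plan takes the finished heterocycle from commercial 24 in one well‑known etherification with no regiochemical question.

Key step: step 3

Assumption: the (5R) epimer of acetal 5 is taken to be the one that crystallises from the acid‑equilibrating mixture, as is known for the parent 5‑menthyloxyfuranone made from (−)‑menthol.

Conventions: "menthyloxy" stands for [(1R,2S,5R)‑5‑methyl‑2‑(propan‑2‑yl)cyclohexyl]oxy; TBDPS is tert‑butyl(diphenyl)silyl; target ring positions are C1 (quaternary), C2 (CH2O), C3 (CH3), C4 (CH2), C5 (alkenyl).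

## Route

Step 1
Reactants: 1 3‑methylfuran‑2‑carboxylic acid
Product: 3 5‑hydroxy‑3‑methylfuran‑2(5H)‑one (racemic), via furan endoperoxide 2 (not isolated)
Conditions: O2, rose bengal (cat.), visible light, MeOH, 0 °C
Reagents that add atoms: oxygen, O=O
Why: Dye‑sensitised photooxygenation: singlet oxygen adds [4+2] across C2 and C5 of the furan, and endoperoxide 2 loses CO2 with O–O cleavage, so the carboxyl‑bearing carbon becomes the lactone carbonyl and the methyl group ends α to it.

Step 2
Reactants: 3 5‑hydroxy‑3‑methylfuran‑2(5H)‑one; 4 (−)‑menthol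
Product: 5 (5R)‑3‑methyl‑5‑[(1R,2S,5R)‑menthyloxy]furan‑2(5H)‑one
Conditions: (+)‑camphor‑10‑sulfonic acid (cat.), toluene, reflux, Dean–Stark; crystallisation from hexane, mother liquor re‑equilibrated with acid
Reagents that add atoms: none
Why: Acid‑catalysed acetalisation of the pseudo‑acid; the acetal carbon epimerises through the oxocarbenium ion under the same catalyst, so crystallisation should collect the less soluble (5R) diastereomer (crystallisation‑induced diastereomer enrichment) and fix the only stereocentre that later controls C1 and C5.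

Step 3
Reactants: 5 (5R)‑3‑methyl‑5‑[(1R,2S,5R)‑menthyloxy]furan‑2(5H)‑one; 6 isoprene
Product: 7 (3R,3aR,7aS)‑5,7a‑dimethyl‑3‑[(1R,2S,5R)‑menthyloxy]‑3a,4,7,7a‑tetrahydro‑2‑benzofuran‑1(3H)‑one (cis‑fused)
Conditions: 6 (10 equiv), BHT (cat.), toluene, sealed tube, 160 °C (or 12 kbar, CH2Cl2, rt)
Reagents that add atoms: none
Why: Thermal, concerted but asynchronous Diels–Alder cycloaddition; the closest precedent is the addition of acyclic dienes to 5‑alkoxyfuran‑2(5H)‑ones, which occurs on the face opposite the alkoxy group. The cyclohexene is closed intermolecularly by two σ‑bonds, C7a–C7 and C3a–C4, formed suprafacially on both partners, so the Z alkene of 5 becomes the cis ring fusion. C7a (later C1) and C3a (later C5) are the new stereocentres: their cis relation follows from this stereospecificity and their absolute sense from the acetal carbon of 5, whose menthyloxy group shields one face of the flat butenolide so that 6 adds anti to it. The methyl group must end at C5, para to the carbonyl‑bearing C7a, because only this regioisomer contracts to the 2‑formyl‑3‑methylcyclopentene; the match of the larger HOMO coefficient at C1 of 6 with the larger LUMO coefficient at the β‑carbon of 5 favours it, and any meta isomer would be removed by chromatography or crystallisation. Endo/exo selectivity does not arise since 6 has unsubstituted termini. The α‑methyl group makes 5 a slow trisubstituted dienophile, hence the excess diene, heat and radical inhibitor, with high pressure as the milder equivalent.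

Step 4
Reactants: 7 (3R,3aR,7aS)‑5,7a‑dimethyl‑3‑menthyloxy‑3a,4,7,7a‑tetrahydro‑2‑benzofuran‑1(3H)‑one
Product: 9 2‑{(3S,4R,5R)‑3‑methyl‑5‑[(1R,2S,5R)‑menthyloxy]‑2‑oxo‑4‑(2‑oxopropyl)oxolan‑3‑yl}acetaldehyde, via secondary ozonide 8 (not isolated)
Conditions: O3 (1 equiv, stopped at first excess), CH2Cl2, −78 °C; then Me2S, −78 °C → rt
Reagents that add atoms: ozone, [O-][O+]=O
Why: Ozonolysis with reductive work‑up; the trisubstituted alkene is the only site that reacts quickly with ozone at −78 °C, and the C5–C6 cleavage gives the methyl ketone on the C3a side and the aldehyde on the C7a side without touching a stereocentre.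

Step 5
Reactants: 9 2‑{(3S,4R,5R)‑3‑methyl‑5‑menthyloxy‑2‑oxo‑4‑(2‑oxopropyl)oxolan‑3‑yl}acetaldehyde
Product: 11 (3R,3aR,6aR)‑5,6a‑dimethyl‑3‑[(1R,2S,5R)‑menthyloxy]‑1‑oxo‑3,3a,4,6a‑tetrahydro‑1H‑cyclopenta[c]furan‑6‑carbaldehyde, via β‑hydroxy aldehyde 10 (not isolated)
Conditions: dibenzylammonium trifluoroacetate (0.3 equiv), toluene, 60 °C
Reagents that add atoms: none
Why: Amine‑salt‑catalysed intramolecular aldol condensation: the secondary amine forms the enamine of the aldehyde far faster than that of the methyl ketone, its α‑carbon closes the five‑membered ring onto the ketone (5‑enolexo), and dehydration of 10 gives the tetrasubstituted enal; no stereocentre is made and none is epimerisable.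

Step 6
Reactants: 11 (3R,3aR,6aR)‑5,6a‑dimethyl‑3‑menthyloxy‑1‑oxo‑3,3a,4,6a‑tetrahydro‑1H‑cyclopenta[c]furan‑6‑carbaldehyde
Product: 13 (3R,3aR,5S,6R,6aR)‑5,6a‑dimethyl‑3‑[(1R,2S,5R)‑menthyloxy]‑1‑oxohexahydro‑1H‑cyclopenta[c]furan‑6‑carbaldehyde (formyl trans to the C5 methyl), via cis aldehyde 12 (not isolated)
Conditions: H2 (5 bar), 10% Pd/C, EtOAc, rt; filter; DBU (0.2 equiv), CH2Cl2, rt
Reagents that add atoms: none
Why: Heterogeneous catalytic hydrogenation should deliver both hydrogens from the convex face of the cis‑fused bicycle (the face of the ring‑fusion hydrogen and angular methyl, away from the lactone), which sets C5 (target C3) with its methyl on the lactone face and leaves the formyl group cis to it in 12. Base epimerisation of the only enolisable centre then moves the formyl group to the convex face, trans to the neighbouring methyl and away from the lactone carbonyl, which is expected to be the more stable arrangement (target C2).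

Step 7
Reactants: 13 (3R,3aR,5S,6R,6aR)‑5,6a‑dimethyl‑3‑menthyloxy‑1‑oxohexahydro‑1H‑cyclopenta[c]furan‑6‑carbaldehyde
Product: 14 (3R,3aR,5S,6R,6aS)‑6‑(hydroxymethyl)‑5,6a‑dimethyl‑3‑[(1R,2S,5R)‑menthyloxy]hexahydro‑1H‑cyclopenta[c]furan‑1‑one
Conditions: NaBH4, THF/MeOH, −20 → 0 °C
Reagents that add atoms: none
Why: Borohydride reduction of an aldehyde in the presence of a lactone; the new hydroxymethyl group is trans to the lactone carbonyl on the adjacent carbon, so translactonisation would need a trans‑fused bicyclo[3.3.0] system and should not occur.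

Step 8
Reactants: 14 (3R,3aR,5S,6R,6aS)‑6‑(hydroxymethyl)‑5,6a‑dimethyl‑3‑menthyloxyhexahydro‑1H‑cyclopenta[c]furan‑1‑one
Product: 15 (3R,3aR,5S,6R,6aS)‑6‑[(TBDPS‑oxy)methyl]‑5,6a‑dimethyl‑3‑[(1R,2S,5R)‑menthyloxy]hexahydro‑1H‑cyclopenta[c]furan‑1‑one
Conditions: TBDPSCl, imidazole, DMAP (cat.), DMF, rt
Reagents that add atoms: tert‑butyl(chloro)diphenylsilane, CC(C)(C)[Si](Cl)(c1ccccc1)c1ccccc1
Why: Standard silylation of a primary alcohol; the tert‑butyldiphenylsilyl ether is chosen because it withstands the aqueous acid of the next step as well as ylide, hydride and magnesium methoxide later.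

Step 9
Reactants: 15 (3R,3aR,5S,6R,6aS)‑6‑[(TBDPS‑oxy)methyl]‑5,6a‑dimethyl‑3‑menthyloxyhexahydro‑1H‑cyclopenta[c]furan‑1‑one
Product: 16 (3aR,5S,6R,6aS)‑6‑[(TBDPS‑oxy)methyl]‑3‑hydroxy‑5,6a‑dimethylhexahydro‑1H‑cyclopenta[c]furan‑1‑one (lactol, anomeric mixture)
Conditions: CF3CO2H/H2O/1,4‑dioxane (2:1:1), 40 °C
Reagents that add atoms: water, O
Why: Acid‑catalysed acetal hydrolysis of the pseudo‑ester releases menthol and leaves the cis formyl acid in its cyclic lactol form; the ring‑fusion carbon is not enolisable while the ring is closed, and tert‑butyldiphenylsilyl ethers of primary alcohols tolerate aqueous trifluoroacetic acid of this strength.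

Step 10
Reactants: 16 (3aR,5S,6R,6aS)‑6‑[(TBDPS‑oxy)methyl]‑3‑hydroxy‑5,6a‑dimethylhexahydro‑1H‑cyclopenta[c]furan‑1‑one
Product: 18 (1R,2R,3S,5S)‑2‑[(TBDPS‑oxy)methyl]‑1,3‑dimethyl‑5‑(2‑methylprop‑1‑enyl)cyclopentane‑1‑carboxylic acid, via open formyl acid 17 (not isolated)
Conditions: i‑PrPPh3I (3 equiv), n‑BuLi (3 equiv), THF, 0 °C; add 16, −78 °C → rt; aq. citric acid work‑up
Reagents that add atoms: isopropyltriphenylphosphonium iodide, CC(C)[P+](c1ccccc1)(c1ccccc1)c1ccccc1.[I-]
Why: Wittig olefination of a γ‑hydroxy lactone: the first equivalent of ylide opens the lactol to the formyl carboxylate 17, the second olefinates the aldehyde faster than C5 can epimerise, and the carboxylate is inert; the mild acidic work‑up avoids protonation of the new alkene.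

Step 11
Reactants: 18 (1R,2R,3S,5S)‑2‑[(TBDPS‑oxy)methyl]‑1,3‑dimethyl‑5‑(2‑methylprop‑1‑enyl)cyclopentane‑1‑carboxylic acid
Product: 19 [(1R,2R,3S,5S)‑2‑[(TBDPS‑oxy)methyl]‑1,3‑dimethyl‑5‑(2‑methylprop‑1‑enyl)cyclopentyl]methanol
Conditions: LiAlH4, THF, 0 °C → rt; aqueous NaOH work‑up
Reagents that add atoms: none
Why: Hydride reduction of a hindered carboxylic acid to the neopentyl alcohol; alkene and silyl ether are inert at or below room temperature.

Step 12
Reactants: 19 [(1R,2R,3S,5S)‑2‑[(TBDPS‑oxy)methyl]‑1,3‑dimethyl‑5‑(2‑methylprop‑1‑enyl)cyclopentyl]methanol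
Product: 20 (1R,2R,3S,5S)‑2‑[(TBDPS‑oxy)methyl]‑1,3‑dimethyl‑5‑(2‑methylprop‑1‑enyl)cyclopentane‑1‑carbaldehyde
Conditions: Dess–Martin periodinane, CH2Cl2, rt
Reagents that add atoms: none
Why: Dess–Martin oxidation of a primary alcohol; the aldehyde has no α‑hydrogen, so it can neither epimerise nor enolise.

Step 13
Reactants: 20 (1R,2R,3S,5S)‑2‑[(TBDPS‑oxy)methyl]‑1,3‑dimethyl‑5‑(2‑methylprop‑1‑enyl)cyclopentane‑1‑carbaldehyde
Product: 21 methyl (2E)‑3‑[(1R,2R,3S,5S)‑2‑[(TBDPS‑oxy)methyl]‑1,3‑dimethyl‑5‑(2‑methylprop‑1‑enyl)cyclopentyl]prop‑2‑enoate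
Conditions: (MeO)2P(O)CH2CO2Me, NaH, THF, 0 → 50 °C
Reagents that add atoms: trimethyl phosphonoacetate, COC(=O)CP(=O)(OC)OC
Why: Horner–Wadsworth–Emmons olefination, which tolerates α‑quaternary aldehydes better than a stabilised Wittig ylide; it adds the two missing carbons of the acid arm, and the alkene geometry is irrelevant because the double bond is reduced next.

Step 14
Reactants: 21 methyl (2E)‑3‑[(1R,2R,3S,5S)‑2‑[(TBDPS‑oxy)methyl]‑1,3‑dimethyl‑5‑(2‑methylprop‑1‑enyl)cyclopentyl]prop‑2‑enoate
Product: 22 methyl 3‑[(1R,2R,3S,5S)‑2‑[(TBDPS‑oxy)methyl]‑1,3‑dimethyl‑5‑(2‑methylprop‑1‑enyl)cyclopentyl]propanoate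
Conditions: Mg turnings, MeOH, rt
Reagents that add atoms: none
Why: Magnesium‑in‑methanol conjugate reduction proceeds by electron transfer to the enoate only, so the isolated trisubstituted alkene that hydrogenation would endanger is left untouched; the methyl ester matches the solvent.

Step 15
Reactants: 22 methyl 3‑[(1R,2R,3S,5S)‑2‑[(TBDPS‑oxy)methyl]‑1,3‑dimethyl‑5‑(2‑methylprop‑1‑enyl)cyclopentyl]propanoate
Product: 23 methyl 3‑[(1R,2R,3S,5S)‑2‑(hydroxymethyl)‑1,3‑dimethyl‑5‑(2‑methylprop‑1‑enyl)cyclopentyl]propanoate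
Conditions: n‑Bu4NF, THF, 0 °C → rt
Reagents that add atoms: none
Why: Fluoride desilylation; lactonisation of the freed alcohol onto the ester would need a seven‑membered ring spanning two trans substituents and should not compete.

Step 16
Reactants: 23 methyl 3‑[(1R,2R,3S,5S)‑2‑(hydroxymethyl)‑1,3‑dimethyl‑5‑(2‑methylprop‑1‑enyl)cyclopentyl]propanoate; 24 umbelliferone
Product: 25 ferulsinaic acid methyl ester, methyl 3‑[(1R,2R,3S,5S)‑1,3‑dimethyl‑5‑(2‑methylprop‑1‑enyl)‑2‑{[(2‑oxo‑2H‑chromen‑7‑yl)oxy]methyl}cyclopentyl]propanoate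
Conditions: PPh3, DIAD, THF, 0 °C → rt
Reagents that add atoms: none
Why: Mitsunobu etherification of a primary alcohol with an acidic phenol, which suits 7‑hydroxycoumarin; the reacting carbon is not a stereocentre, and neutral conditions spare the ester and the alkene.

Step 17
Reactants: 25 ferulsinaic acid methyl ester
Product: 27 ferulsinaic acid, 3‑[(1R,2R,3S,5S)‑1,3‑dimethyl‑5‑(2‑methylprop‑1‑enyl)‑2‑{[(2‑oxo‑2H‑chromen‑7‑yl)oxy]methyl}cyclopentyl]propanoic acid, via ring‑opened (Z)‑coumarinic diacid 26 (not isolated)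
Conditions: LiOH (6 equiv), THF/MeOH/H2O, rt, dark; then 1 M HCl to pH 2, rt
Reagents that add atoms: lithium hydroxide, [Li+].[OH-]
Why: Saponification; excess hydroxide also opens the coumarin lactone to the (Z)‑2‑hydroxycinnamate, which keeps its geometry in the dark at room temperature and closes again spontaneously on acidification, so the only net change is ester to acid.

## Compound list

1 | 3‑methylfuran‑2‑carboxylic acid | Cc1ccoc1C(=O)O | starting material
2 | 6‑methyl‑2,3,7‑trioxabicyclo[2.2.1]hept‑5‑ene‑1‑carboxylic acid (furan endoperoxide, racemic) | OC(=O)C12OOC(C=C1C)O2 | intermediate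
3 | 5‑hydroxy‑3‑methylfuran‑2(5H)‑one (racemic) | CC1=CC(O)OC1=O | intermediate
4 | (−)‑menthol, (1R,2S,5R)‑5‑methyl‑2‑(propan‑2‑yl)cyclohexan‑1‑ol | CC(C)[C@@H]1CC[C@@H](C)C[C@H]1O | starting material
5 | (5R)‑3‑methyl‑5‑[(1R,2S,5R)‑menthyloxy]furan‑2(5H)‑one | O=C1O[C@@H](O[C@@H]2C[C@H](C)CC[C@H]2C(C)C)C=C1C | intermediate
6 | isoprene (2‑methylbuta‑1,3‑diene) | CC(=C)C=C | starting material
7 | (3R,3aR,7aS)‑5,7a‑dimethyl‑3‑[(1R,2S,5R)‑menthyloxy]‑3a,4,7,7a‑tetrahydro‑2‑benzofuran‑1(3H)‑one (cis‑fused, menthyloxy trans to the carbocycle) | O=C2O[C@@H](O[C@@H]3C[C@H](C)CC[C@H]3C(C)C)[C@@H]1CC(C)=CC[C@@]12C | intermediate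
8 | secondary ozonide of 7 (1,2,4‑trioxolane spanning former C5 and C6, mixture at the two new centres) | O=C2O[C@@H](O[C@@H]3C[C@H](C)CC[C@H]3C(C)C)[C@@H]1CC4(C)OOC(O4)C[C@@]12C | intermediate
9 | 2‑{(3S,4R,5R)‑3‑methyl‑5‑[(1R,2S,5R)‑menthyloxy]‑2‑oxo‑4‑(2‑oxopropyl)oxolan‑3‑yl}acetaldehyde | O=C2O[C@@H](O[C@@H]3C[C@H](C)CC[C@H]3C(C)C)[C@H](CC(C)=O)[C@]2(C)CC=O | intermediate
10 | (3R,3aR,6aR)‑5‑hydroxy‑5,6a‑dimethyl‑3‑[(1R,2S,5R)‑menthyloxy]‑1‑oxohexahydro‑1H‑cyclopenta[c]furan‑6‑carbaldehyde (aldol, mixture at C5 and C6) | O=C2O[C@@H](O[C@@H]3C[C@H](C)CC[C@H]3C(C)C)[C@@H]1CC(C)(O)C(C=O)[C@@]12C | intermediate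
11 | (3R,3aR,6aR)‑5,6a‑dimethyl‑3‑[(1R,2S,5R)‑menthyloxy]‑1‑oxo‑3,3a,4,6a‑tetrahydro‑1H‑cyclopenta[c]furan‑6‑carbaldehyde | O=C2O[C@@H](O[C@@H]3C[C@H](C)CC[C@H]3C(C)C)[C@@H]1CC(C)=C(C=O)[C@@]12C | intermediate
12 | (3R,3aR,5S,6S,6aR)‑5,6a‑dimethyl‑3‑[(1R,2S,5R)‑menthyloxy]‑1‑oxohexahydro‑1H‑cyclopenta[c]furan‑6‑carbaldehyde (formyl cis to the C5 methyl, both on the lactone face) | O=C2O[C@@H](O[C@@H]3C[C@H](C)CC[C@H]3C(C)C)[C@@H]1C[C@H](C)[C@H](C=O)[C@@]12C | intermediate
13 | (3R,3aR,5S,6R,6aR)‑5,6a‑dimethyl‑3‑[(1R,2S,5R)‑menthyloxy]‑1‑oxohexahydro‑1H‑cyclopenta[c]furan‑6‑carbaldehyde (formyl trans to the C5 methyl, cis to the angular methyl) | O=C2O[C@@H](O[C@@H]3C[C@H](C)CC[C@H]3C(C)C)[C@@H]1C[C@H](C)[C@@H](C=O)[C@@]12C | intermediate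
14 | (3R,3aR,5S,6R,6aS)‑6‑(hydroxymethyl)‑5,6a‑dimethyl‑3‑[(1R,2S,5R)‑menthyloxy]hexahydro‑1H‑cyclopenta[c]furan‑1‑one | O=C2O[C@@H](O[C@@H]3C[C@H](C)CC[C@H]3C(C)C)[C@@H]1C[C@H](C)[C@@H](CO)[C@@]12C | intermediate
15 | (3R,3aR,5S,6R,6aS)‑6‑{[tert‑butyl(diphenyl)silyl]oxymethyl}‑5,6a‑dimethyl‑3‑[(1R,2S,5R)‑menthyloxy]hexahydro‑1H‑cyclopenta[c]furan‑1‑one | O=C2O[C@@H](O[C@@H]3C[C@H](C)CC[C@H]3C(C)C)[C@@H]1C[C@H](C)[C@@H](CO[Si](c4ccccc4)(c4ccccc4)C(C)(C)C)[C@@]12C | intermediate
16 | (3aR,5S,6R,6aS)‑6‑{[tert‑butyl(diphenyl)silyl]oxymethyl}‑3‑hydroxy‑5,6a‑dimethylhexahydro‑1H‑cyclopenta[c]furan‑1‑one (anomeric mixture) | O=C2OC(O)[C@@H]1C[C@H](C)[C@@H](CO[Si](c4ccccc4)(c4ccccc4)C(C)(C)C)[C@@]12C | intermediate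
17 | (1S,2R,3S,5R)‑2‑{[tert‑butyl(diphenyl)silyl]oxymethyl}‑5‑formyl‑1,3‑dimethylcyclopentane‑1‑carboxylic acid | O=C[C@@H]1C[C@H](C)[C@@H](CO[Si](c2ccccc2)(c2ccccc2)C(C)(C)C)[C@]1(C)C(=O)O | intermediate
18 | (1R,2R,3S,5S)‑2‑{[tert‑butyl(diphenyl)silyl]oxymethyl}‑1,3‑dimethyl‑5‑(2‑methylprop‑1‑enyl)cyclopentane‑1‑carboxylic acid | CC(C)=C[C@@H]1C[C@H](C)[C@@H](CO[Si](c2ccccc2)(c2ccccc2)C(C)(C)C)[C@]1(C)C(=O)O | intermediate
19 | [(1R,2R,3S,5S)‑2‑{[tert‑butyl(diphenyl)silyl]oxymethyl}‑1,3‑dimethyl‑5‑(2‑methylprop‑1‑enyl)cyclopentyl]methanol | CC(C)=C[C@@H]1C[C@H](C)[C@@H](CO[Si](c2ccccc2)(c2ccccc2)C(C)(C)C)[C@]1(C)CO | intermediate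
20 | (1R,2R,3S,5S)‑2‑{[tert‑butyl(diphenyl)silyl]oxymethyl}‑1,3‑dimethyl‑5‑(2‑methylprop‑1‑enyl)cyclopentane‑1‑carbaldehyde | CC(C)=C[C@@H]1C[C@H](C)[C@@H](CO[Si](c2ccccc2)(c2ccccc2)C(C)(C)C)[C@]1(C)C=O | intermediate
21 | methyl (2E)‑3‑[(1R,2R,3S,5S)‑2‑{[tert‑butyl(diphenyl)silyl]oxymethyl}‑1,3‑dimethyl‑5‑(2‑methylprop‑1‑enyl)cyclopentyl]prop‑2‑enoate | CC(C)=C[C@@H]1C[C@H](C)[C@@H](CO[Si](c2ccccc2)(c2ccccc2)C(C)(C)C)[C@]1(C)/C=C/C(=O)OC | intermediate
22 | methyl 3‑[(1R,2R,3S,5S)‑2‑{[tert‑butyl(diphenyl)silyl]oxymethyl}‑1,3‑dimethyl‑5‑(2‑methylprop‑1‑enyl)cyclopentyl]propanoate | CC(C)=C[C@@H]1C[C@H](C)[C@@H](CO[Si](c2ccccc2)(c2ccccc2)C(C)(C)C)[C@]1(C)CCC(=O)OC | intermediate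
23 | methyl 3‑[(1R,2R,3S,5S)‑2‑(hydroxymethyl)‑1,3‑dimethyl‑5‑(2‑methylprop‑1‑enyl)cyclopentyl]propanoate | CC(C)=C[C@@H]1C[C@H](C)[C@@H](CO)[C@]1(C)CCC(=O)OC | intermediate
24 | umbelliferone (7‑hydroxy‑2H‑chromen‑2‑one) | Oc1ccc2ccc(=O)oc2c1 | starting material
25 | ferulsinaic acid methyl ester, methyl 3‑[(1R,2R,3S,5S)‑1,3‑dimethyl‑5‑(2‑methylprop‑1‑enyl)‑2‑{[(2‑oxo‑2H‑chromen‑7‑yl)oxy]methyl}cyclopentyl]propanoate | CC(C)=C[C@@H]1C[C@H](C)[C@@H](COc2ccc3ccc(=O)oc3c2)[C@]1(C)CCC(=O)OC | intermediate
26 | (2Z)‑3‑[4‑{[(1R,2R,3S,5S)‑2‑(2‑carboxyethyl)‑2,5‑dimethyl‑3‑(2‑methylprop‑1‑enyl)cyclopentyl]methoxy}‑2‑hydroxyphenyl]prop‑2‑enoic acid (ring‑opened coumarin; descriptors refer to the ring numbering of 27) | CC(C)=C[C@@H]1C[C@H](C)[C@@H](COc2ccc(/C=C\C(=O)O)c(O)c2)[C@]1(C)CCC(=O)O | intermediate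
27 | ferulsinaic acid, 3‑[(1R,2R,3S,5S)‑1,3‑dimethyl‑5‑(2‑methylprop‑1‑enyl)‑2‑{[(2‑oxo‑2H‑chromen‑7‑yl)oxy]methyl}cyclopentyl]propanoic acid | CC(C)=C[C@@H]1C[C@H](C)[C@@H](COc2ccc3ccc(=O)oc3c2)[C@]1(C)CCC(=O)O | target

## Step count and weakest steps

Total step count: 17. Longest linear sequence: 17 steps, from 1 to 27; 4, 6 and 24 enter as commercial reagents.

**Step 3 (key step).** Two things may go wrong: insufficient conversion because the α‑methyl group retards the dienophile, and incomplete para regioselectivity, since a single methyl group polarises the diene only weakly. Facial selectivity is the safer element.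
- Fallback: starting from 5, cycloaddition with the more electron‑rich and strongly para‑directing 2‑(trimethylsilyloxy)buta‑1,3‑diene (toluene, 110 °C) should give the silyl enol ether (3R,3aR,7aS)‑7a‑methyl‑3‑menthyloxy‑5‑(trimethylsilyloxy)‑3a,4,7,7a‑tetrahydro‑2‑benzofuran‑1(3H)‑one F1, whose double bond already lies between C5 and C6.
- Fluoride‑triggered triflation (CsF, PhNTf2, DME) would convert it without loss of regiochemistry into the enol triflate (3R,3aR,7aS)‑7a‑methyl‑3‑menthyloxy‑1‑oxo‑1,3,3a,4,7,7a‑hexahydro‑2‑benzofuran‑5‑yl trifluoromethanesulfonate F2.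
- Negishi methylation (MeZnCl, Pd(PPh3)4, THF, 50 °C) would rejoin the route at 7.

**Step 5.** The ring may close the other way round, through the ketone α‑carbon onto the aldehyde, or close slowly because the nucleophilic carbon sits next to the quaternary centre.
- Fallback: starting from 9, the aldehyde alone is condensed with one equivalent of pyrrolidine (4 Å molecular sieves, CH2Cl2, 0 °C) to the isolated enamine 1‑[(E)‑2‑{(3S,4R,5R)‑3‑methyl‑5‑menthyloxy‑2‑oxo‑4‑(2‑oxopropyl)oxolan‑3‑yl}ethenyl]pyrrolidine F3, so the nucleophile is fixed before any ring is formed.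
- Acetic acid in toluene at 60 °C would then drive addition to the ketone and elimination of the amine, returning to the route at 11.

**Step 6.** Hydrogen uptake at the tetrasubstituted alkene may be slow, with competing reduction of the formyl group. Delivery from the concave face would misplace the C3 methyl, and the base equilibration may stop at an unfavourable epimer ratio at C2, in which case the minor epimer would be recycled.
- Fallback: starting from 11, Luche reduction (NaBH4, CeCl3·7H2O, MeOH, 0 °C) gives the allylic alcohol (3R,3aR,6aR)‑6‑(hydroxymethyl)‑5,6a‑dimethyl‑3‑menthyloxy‑3,3a,4,6a‑tetrahydro‑1H‑cyclopenta[c]furan‑1‑one F4.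
- Homogeneous hydrogenation with [Ir(cod)(PCy3)(py)]PF6 (H2, CH2Cl2), which accepts tetrasubstituted alkenes bound through a neighbouring hydroxyl group and is more sensitive to the shape of the bicycle, gives the saturated alcohol (3R,3aR,5S,6S,6aS)‑6‑(hydroxymethyl)‑5,6a‑dimethyl‑3‑menthyloxyhexahydro‑1H‑cyclopenta[c]furan‑1‑one F5.
- Dess–Martin oxidation leads to 12, where the route is rejoined before the base equilibration to 13.

**Step 9.** The acyl acetal is electron‑poor and hydrolyses slowly, so loss of the silyl ether may set in before the menthyl group is released.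
- Fallback: starting from 15, LiAlH4 (THF, 0 °C) reduces the lactone acetal to the diol [(1R,2R,3S,5R)‑2‑{[tert‑butyl(diphenyl)silyl]oxymethyl}‑1,3‑dimethylcyclopentane‑1,5‑diyl]dimethanol F6 with release of menthol.
- TEMPO with PhI(OAc)2 oxidises the less hindered hydroxymethyl group on the ring CH and closes the lactone (3aS,4R,5S,6aR)‑4‑{[tert‑butyl(diphenyl)silyl]oxymethyl}‑3a,5‑dimethylhexahydro‑1H‑cyclopenta[c]furan‑1‑one F7.
- i‑Bu2AlH (CH2Cl2, −78 °C) gives the lactol (3aS,4R,5S,6aR)‑4‑{[tert‑butyl(diphenyl)silyl]oxymethyl}‑3a,5‑dimethylhexahydro‑1H‑cyclopenta[c]furan‑1‑ol F8.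
- Wittig reaction with the isopropylidene ylide of step 10 returns to the route at 19, bypassing 16 to 18.

**Step 16.** Displacement of the alkoxyphosphonium ion at the β‑branched primary carbon may be slow, so alkylation of the hydrazide by‑product could overtake the phenol.
- Fallback: starting from 23, Tf2O and 2,6‑lutidine (CH2Cl2, −78 °C) give the triflate methyl 3‑[(1R,2R,3S,5S)‑1,3‑dimethyl‑5‑(2‑methylprop‑1‑enyl)‑2‑{[(trifluoromethanesulfonyl)oxy]methyl}cyclopentyl]propanoate F9.
- Williamson displacement with 24 and Cs2CO3 (MeCN, 0 °C → rt) returns to the route at 25.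

## Further compounds

F1 | step 3 | (3R,3aR,7aS)‑7a‑methyl‑3‑[(1R,2S,5R)‑menthyloxy]‑5‑(trimethylsilyloxy)‑3a,4,7,7a‑tetrahydro‑2‑benzofuran‑1(3H)‑one | O=C2O[C@@H](O[C@@H]3C[C@H](C)CC[C@H]3C(C)C)[C@@H]1CC(O[Si](C)(C)C)=CC[C@@]12C
F2 | step 3 | (3R,3aR,7aS)‑7a‑methyl‑3‑[(1R,2S,5R)‑menthyloxy]‑1‑oxo‑1,3,3a,4,7,7a‑hexahydro‑2‑benzofuran‑5‑yl trifluoromethanesulfonate | O=C2O[C@@H](O[C@@H]3C[C@H](C)CC[C@H]3C(C)C)[C@@H]1CC(OS(=O)(=O)C(F)(F)F)=CC[C@@]12C
F3 | step 5 | 1‑[(E)‑2‑{(3S,4R,5R)‑3‑methyl‑5‑[(1R,2S,5R)‑menthyloxy]‑2‑oxo‑4‑(2‑oxopropyl)oxolan‑3‑yl}ethenyl]pyrrolidine | O=C2O[C@@H](O[C@@H]3C[C@H](C)CC[C@H]3C(C)C)[C@H](CC(C)=O)[C@]2(C)/C=C/N4CCCC4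
F4 | step 6 | (3R,3aR,6aR)‑6‑(hydroxymethyl)‑5,6a‑dimethyl‑3‑[(1R,2S,5R)‑menthyloxy]‑3,3a,4,6a‑tetrahydro‑1H‑cyclopenta[c]furan‑1‑one | O=C2O[C@@H](O[C@@H]3C[C@H](C)CC[C@H]3C(C)C)[C@@H]1CC(C)=C(CO)[C@@]12C
F5 | step 6 | (3R,3aR,5S,6S,6aS)‑6‑(hydroxymethyl)‑5,6a‑dimethyl‑3‑[(1R,2S,5R)‑menthyloxy]hexahydro‑1H‑cyclopenta[c]furan‑1‑one | O=C2O[C@@H](O[C@@H]3C[C@H](C)CC[C@H]3C(C)C)[C@@H]1C[C@H](C)[C@H](CO)[C@@]12C
F6 | step 9 | [(1R,2R,3S,5R)‑2‑{[tert‑butyl(diphenyl)silyl]oxymethyl}‑1,3‑dimethylcyclopentane‑1,5‑diyl]dimethanol | OC[C@@H]1C[C@H](C)[C@@H](CO[Si](c2ccccc2)(c2ccccc2)C(C)(C)C)[C@]1(C)CO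
F7 | step 9 | (3aS,4R,5S,6aR)‑4‑{[tert‑butyl(diphenyl)silyl]oxymethyl}‑3a,5‑dimethylhexahydro‑1H‑cyclopenta[c]furan‑1‑one | O=C3[C@@H]1C[C@H](C)[C@@H](CO[Si](c2ccccc2)(c2ccccc2)C(C)(C)C)[C@]1(C)CO3
F8 | step 9 | (3aS,4R,5S,6aR)‑4‑{[tert‑butyl(diphenyl)silyl]oxymethyl}‑3a,5‑dimethylhexahydro‑1H‑cyclopenta[c]furan‑1‑ol (anomeric mixture) | OC3[C@@H]1C[C@H](C)[C@@H](CO[Si](c2ccccc2)(c2ccccc2)C(C)(C)C)[C@]1(C)CO3
F9 | step 16 | methyl 3‑[(1R,2R,3S,5S)‑1,3‑dimethyl‑5‑(2‑methylprop‑1‑enyl)‑2‑{[(trifluoromethanesulfonyl)oxy]methyl}cyclopentyl]propanoate | CC(C)=C[C@@H]1C[C@H](C)[C@@H](COS(=O)(=O)C(F)(F)F)[C@]1(C)CCC(=O)OC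
A1 | alternative 1 | methyl 3‑[(1R,3S,5S)‑1,3‑dimethyl‑5‑(2‑methylprop‑1‑enyl)‑2‑oxocyclopentyl]propanoate | CC(C)=C[C@@H]1C[C@H](C)C(=O)[C@]1(C)CCC(=O)OC
A2 | alternative 1 | methyl 3‑[(1R,2S)‑1‑methyl‑2‑(2‑methylprop‑1‑enyl)‑4‑oxocyclobutyl]propanoate | CC(C)=C[C@@H]1CC(=O)[C@]1(C)CCC(=O)OC
A3 | alternative 1 | diazoethane | CC=[N+]=[N-]
A4 | alternative 2 | (7aR)‑7a‑methyl‑2,3,7,7a‑tetrahydro‑1H‑indene‑1,5(6H)‑dione | C[C@@]12CCC(=O)C=C1CCC2=O
A5 | alternative 2 | 2‑methyl‑2‑(3‑oxobutyl)cyclopentane‑1,3‑dione | CC(=O)CCC1(C)C(=O)CCC1=O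
A6 | alternative 2 | D‑proline, (2R)‑pyrrolidine‑2‑carboxylic acid | OC(=O)[C@H]1CCCN1
A7 | alternative 3 | ferulsinaic acid methyl ester (identical with 25) | CC(C)=C[C@@H]1C[C@H](C)[C@@H](COc2ccc3ccc(=O)oc3c2)[C@]1(C)CCC(=O)OC
A8 | alternative 3 | methyl 3‑[(1R,2R,3S,5S)‑1,3‑dimethyl‑5‑(2‑methylprop‑1‑enyl)‑2‑{[3‑(prop‑2‑ynoyloxy)phenoxy]methyl}cyclopentyl]propanoate | CC(C)=C[C@@H]1C[C@H](C)[C@@H](COc2cccc(OC(=O)C#C)c2)[C@]1(C)CCC(=O)OC
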